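Retrosynthetic cuts, in order: both phenols (5-OH, 3'-OH) go back to benzyl ethers and C5–OBn goes back to C5–F. Ring C is then cut at C3–C4 and at O1–C8a, which leaves a B-ring methyl ketone and an A-ring acid chloride.
Enabling feature: on ring A, the oxygen-bearing carbons C5 and C8a are the two ortho neighbours of C4a, which holds the C4 carbonyl, and the 7-OMe is para to C4a. Ring A therefore maps onto a mirror-symmetric 2,6-difluoro-4-methoxybenzoyl group with two identical C–F bonds, both activated for SNAr by that carbonyl.
Forward: rings A and B are bought as arenes. Ring B gets its C3' oxygen by directed lithiation–oxidation and its acetyl group (future C2 and C3) by Friedel–Crafts acylation. Ring C, the only ring made, closes in step 6, and fluoride-to-benzyloxy exchange at C5 followed by one hydrogenolysis finishes the route.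
Stereochemistry: nothing has to be set, because the flavone has no stereocentre and no configurationally stable axis.

Key step: step 6

Remark: the target SMILES carries no stereodescriptor and the molecule is achiral, so the task reduces to making the one constitution drawn.

Step 1
Reactants: 1 1,2,4-trimethoxybenzene
Product: 4 2,3,6-trimethoxyphenol, via 2,3,6-trimethoxyphenyllithium 2 (not isolated), via dimethyl 2,3,6-trimethoxyphenylboronate 3 (not isolated)
Conditions: n-BuLi, THF, 0 °C → rt; B(OMe)3, −78 °C → rt; 30% H2O2, AcOH, 0 °C → rt
Reagents that add atoms: n-butyllithium [Li]CCCC (Li of 2); trimethyl borate COB(OC)OC (boron unit of 3); hydrogen peroxide OO (phenol oxygen of 4)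
Why: Directed ortho-metalation removes the C3 proton, the only one held between two coordinating methoxy groups, and borylation followed by peroxide-induced 1,2-aryl migration (boronate oxidation) turns that C–Li bond into C–OH at the same carbon.

Step 2
Reactants: 4 2,3,6-trimethoxyphenol
Product: 5 2,3,6-trimethoxyphenyl acetate
Conditions: Ac2O, pyridine, cat. DMAP, CH2Cl2, rt
Reagents that add atoms: acetic anhydride CC(=O)OC(C)=O
Why: DMAP-catalysed O-acylation of a phenol is reliable even with two ortho methoxy groups, and the ester makes this oxygen the weakest donor on the ring for step 3.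

Step 3
Reactants: 5 2,3,6-trimethoxyphenyl acetate; 6 acetyl chloride
Product: 7 3-acetyl-2,5,6-trimethoxyphenyl acetate (3-acetoxy-2,4,5-trimethoxyacetophenone)
Conditions: AcCl, SnCl4, CH2Cl2, −10 → 0 °C
Reagents that add atoms: none
Why: Friedel–Crafts acylation should take the C–H that is para to the 2-methoxy and ortho to the 6-methoxy group rather than the one para to the weakly donating acetoxy group, and SnCl4 at or below 0 °C is too mild for Fries migration or for cleavage of the methyl ether beside the new ketone.

Step 4
Reactants: 7 3-acetyl-2,5,6-trimethoxyphenyl acetate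
Product: 9 3-benzyloxy-2,4,5-trimethoxyacetophenone, via 3-hydroxy-2,4,5-trimethoxyacetophenone 8 (not isolated)
Conditions: K2CO3, MeOH, rt, Ar; concentrate; BnBr, K2CO3, DMF, 50 °C
Reagents that add atoms: benzyl bromide BrCc1ccccc1
Why: Carbonate-catalysed transesterification (Zemplén-type deacetylation) frees the phenoxide, which is trapped by Williamson etherification, and carbonate is too weak a base to cause C-benzylation or aldol reaction of the methyl ketone.

Step 5
Reactants: 10 2,6-difluoro-4-methoxybenzoic acid
Product: 11 2,6-difluoro-4-methoxybenzoyl chloride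
Conditions: (COCl)2, cat. DMF, CH2Cl2, 0 °C → rt
Reagents that add atoms: oxalyl chloride O=C(Cl)C(=O)Cl
Why: Acid chloride formation through the catalytic Vilsmeier-type chloroiminium species runs cold and without base, so the aryl fluorides and the methyl ether are left untouched.

Step 6
Reactants: 9 3-benzyloxy-2,4,5-trimethoxyacetophenone; 11 2,6-difluoro-4-methoxybenzoyl chloride
Product: 14 3'-benzyloxy-5-fluoro-7,2',4',5'-tetramethoxyflavone, via B-ring lithium enolate 12 (not isolated), via difluoroaryl 1,3-diketone 13 (not isolated)
Conditions: 9, LiHMDS (2.2 equiv), THF, −78 °C; 11, −78 → 0 °C; 1 M HCl quench, crude 13 taken on; K2CO3, DMF, 80 °C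
Reagents that add atoms: lithium hexamethyldisilazide [Li]N([Si](C)(C)C)[Si](C)(C)C (Li of 12 only; no reagent atom remains in 14)
Why: LiHMDS converts 9 into lithium enolate 12, whose carbon attacks acid chloride 11 to form C3–C4, and the second equivalent of base immediately deprotonates 13, which shields it from further acylation. With K2CO3 in warm DMF the enolate oxygen next to ring B adds to one C–F carbon of ring A, the Meisenheimer anion is delocalised into the ortho C4 carbonyl, and loss of fluoride gives O1–C8a. The closest known reaction type is the tandem C-acylation/intramolecular SNAr of aryl methyl ketone enolates with 2-halobenzoyl chlorides, which is an established route to flavones. The pyranone closes as a six-membered, formally 6-endo-trig addition–elimination, and no stereocentre is created. C- over O-acylation is favoured by the tightly bound lithium counter-ion in THF at −78 °C, and any enol ester that forms can still act as an acyl donor toward remaining enolate, so the material funnels to the chelated diketonate. Site selectivity needs no control because the two fluorines are related by the symmetry of the aroyl unit, and a second displacement cannot follow because the fluorine left at C5 has no internal nucleophile within reach.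

Step 7
Reactants: 14 3'-benzyloxy-5-fluoro-7,2',4',5'-tetramethoxyflavone
Product: 15 5,3'-bis(benzyloxy)-7,2',4',5'-tetramethoxyflavone
Conditions: BnOH, NaH, THF, 0 °C; then 14, 0 → 60 °C
Reagents that add atoms: benzyl alcohol OCc1ccccc1
Why: In this intermolecular SNAr the C5–F bond is ortho to the C4 carbonyl that takes up the charge of the Meisenheimer anion, the ring donors 7-OMe and O1 are meta to the attacked carbon and do not oppose it, and any alkoxide addition at C2 is reversible whereas loss of fluoride is not.

Step 8
Reactants: 15 5,3'-bis(benzyloxy)-7,2',4',5'-tetramethoxyflavone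
Product: 16 5,3'-dihydroxy-7,2',4',5'-tetramethoxyflavone
Conditions: H2 (1 atm), 10% Pd/C, EtOAc–MeOH, rt
Reagents that add atoms: none
Why: Catalytic hydrogenolysis cleaves both aryl benzyl ethers at 1 atm and room temperature, conditions under which the conjugated C2=C3 bond of a flavone, the C4 carbonyl and the methyl ethers normally persist.

Compound list
1 | 1,2,4-trimethoxybenzene | COc1ccc(OC)c(OC)c1 | starting material
2 | 2,3,6-trimethoxyphenyllithium | [Li]c1c(OC)ccc(OC)c1OC | intermediate
3 | dimethyl (2,3,6-trimethoxyphenyl)boronate | COB(OC)c1c(OC)ccc(OC)c1OC | intermediate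
4 | 2,3,6-trimethoxyphenol | COc1ccc(OC)c(OC)c1O | intermediate
5 | 2,3,6-trimethoxyphenyl acetate | COc1ccc(OC)c(OC)c1OC(C)=O | intermediate
6 | acetyl chloride | CC(=O)Cl | starting material
7 | 3-acetyl-2,5,6-trimethoxyphenyl acetate (3-acetoxy-2,4,5-trimethoxyacetophenone) | CC(=O)c1cc(OC)c(OC)c(OC(C)=O)c1OC | intermediate
8 | 3-hydroxy-2,4,5-trimethoxyacetophenone | CC(=O)c1cc(OC)c(OC)c(O)c1OC | intermediate
9 | 3-benzyloxy-2,4,5-trimethoxyacetophenone | CC(=O)c1cc(OC)c(OC)c(OCc2ccccc2)c1OC | intermediate
10 | 2,6-difluoro-4-methoxybenzoic acid | COc1cc(F)c(C(=O)O)c(F)c1 | starting material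
11 | 2,6-difluoro-4-methoxybenzoyl chloride | COc1cc(F)c(C(=O)Cl)c(F)c1 | intermediate
12 | lithium 1-(3-benzyloxy-2,4,5-trimethoxyphenyl)ethenolate | [Li]OC(=C)c1cc(OC)c(OC)c(OCc2ccccc2)c1OC | intermediate
13 | 1-(3-benzyloxy-2,4,5-trimethoxyphenyl)-3-(2,6-difluoro-4-methoxyphenyl)propane-1,3-dione | COc1cc(F)c(C(=O)CC(=O)c2cc(OC)c(OC)c(OCc3ccccc3)c2OC)c(F)c1 | intermediate
14 | 3'-benzyloxy-5-fluoro-7,2',4',5'-tetramethoxyflavone | COc1cc(F)c2c(=O)cc(-c3cc(OC)c(OC)c(OCc4ccccc4)c3OC)oc2c1 | intermediate
15 | 5,3'-bis(benzyloxy)-7,2',4',5'-tetramethoxyflavone | COc1cc(OCc2ccccc2)c3c(=O)cc(-c4cc(OC)c(OC)c(OCc5ccccc5)c4OC)oc3c1 | intermediate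
16 | 5,3'-dihydroxy-7,2',4',5'-tetramethoxyflavone | COc1cc(O)c2c(=O)cc(-c3cc(OC)c(OC)c(O)c3OC)oc2c1 | target

Total step count: 8. Longest linear sequence: 7 (steps 1, 2, 3, 4, 6, 7, 8). Step 5 is a one-step side branch.

Steps most likely to fail

1. Step 7.
- **Risk:** Fluoride displacement may be slow, because the activating C4 carbonyl is only a vinylogous ester. Alkoxide addition at C2 and opening of the pyranone may then compete on prolonged heating.
- **Fallback (from 11 and 9, back at 15):** The C5 oxygen is installed before the annulation, on a better activated ring.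
  - Acid chloride 11 is esterified with benzyl alcohol (Et3N, CH2Cl2) to benzyl 2,6-difluoro-4-methoxybenzoate F1.
  - One equivalent of sodium benzyloxide in THF displaces one of the two equivalent, ester-activated fluorides to give benzyl 2-benzyloxy-6-fluoro-4-methoxybenzoate F2. Alkoxide exchange at the ester is degenerate.
  - Saponification (KOH, aqueous EtOH, heat) gives 2-benzyloxy-6-fluoro-4-methoxybenzoic acid F3.
  - Oxalyl chloride with catalytic DMF gives 2-benzyloxy-6-fluoro-4-methoxybenzoyl chloride F4.
  - Acylation of enolate 12 with F4 under the conditions of step 6 gives 1-(2-benzyloxy-6-fluoro-4-methoxyphenyl)-3-(3-benzyloxy-2,4,5-trimethoxyphenyl)propane-1,3-dione F5, which has a single fluoride left to displace. K2CO3 in DMF closes it directly to 15.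

2. Step 3.
- **Risk:** Regiocontrol between the two free ring positions may erode. The Lewis acid may also cleave the methyl ether next to the new ketone or cause the O-acetyl group to migrate.
- **Fallback (from 1 and 6, back at 8):** The two ring-B functionalisations are done in the reverse order, so that each follows a firmly established preference.
  - Friedel–Crafts acetylation of 1 with 6 goes to its most activated position and gives 2,4,5-trimethoxyacetophenone F6.
  - Ethylene glycol and TsOH in toluene with water removal mask the ketone as 2-methyl-2-(2,4,5-trimethoxyphenyl)-1,3-dioxolane F7.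
  - n-BuLi then removes the proton between the 2- and 4-methoxy groups, and the B(OMe)3/H2O2 sequence of step 1 gives 3-(2-methyl-1,3-dioxolan-2-yl)-2,5,6-trimethoxyphenol F8.
  - Dilute HCl in THF releases 8, which is benzylated as in the second half of step 4.

3. Step 6.
- **Risk:** The enolate may be O-acylated. Proton exchange between the diketone and unreacted enolate may stall conversion. The amide base may attack the acid chloride.
- **Fallback (from 9 and 11, back at 13 and then 14):** The hard lithium enolate is replaced by soft enolisation, and the two bond formations are run as separate, isolated operations.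
  - Acid chloride 11 reacts with 1H-benzotriazole and Et3N to give 1-(2,6-difluoro-4-methoxybenzoyl)-1H-benzotriazole F9.
  - Ketone 9, F9, MgBr2·OEt2 and i-Pr2NEt in CH2Cl2 at rt form a magnesium-chelated enolate that is acylated on carbon to give 13.
  - 13 is purified and then cyclised with K2CO3 in DMF to 14.

Further compounds
F1 | step 7 | benzyl 2,6-difluoro-4-methoxybenzoate | COc1cc(F)c(C(=O)OCc2ccccc2)c(F)c1
F2 | step 7 | benzyl 2-benzyloxy-6-fluoro-4-methoxybenzoate | COc1cc(F)c(C(=O)OCc2ccccc2)c(OCc3ccccc3)c1
F3 | step 7 | 2-benzyloxy-6-fluoro-4-methoxybenzoic acid | COc1cc(F)c(C(=O)O)c(OCc2ccccc2)c1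
F4 | step 7 | 2-benzyloxy-6-fluoro-4-methoxybenzoyl chloride | COc1cc(F)c(C(=O)Cl)c(OCc2ccccc2)c1
F5 | step 7 | 1-(2-benzyloxy-6-fluoro-4-methoxyphenyl)-3-(3-benzyloxy-2,4,5-trimethoxyphenyl)propane-1,3-dione | COc1cc(F)c(C(=O)CC(=O)c2cc(OC)c(OC)c(OCc3ccccc3)c2OC)c(OCc4ccccc4)c1
F6 | step 3 | 2,4,5-trimethoxyacetophenone | CC(=O)c1cc(OC)c(OC)cc1OC
F7 | step 3 | 2-methyl-2-(2,4,5-trimethoxyphenyl)-1,3-dioxolane | CC1(OCCO1)c2cc(OC)c(OC)cc2OC
F8 | step 3 | 3-(2-methyl-1,3-dioxolan-2-yl)-2,5,6-trimethoxyphenol | CC1(OCCO1)c2cc(OC)c(OC)c(O)c2OC
F9 | step 6 | 1-(2,6-difluoro-4-methoxybenzoyl)-1H-benzotriazole | COc1cc(F)c(C(=O)n2nnc3ccccc32)c(F)c1
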